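The central 2,4-disubstituted oxazole is cut across its O1–C5 and N3–C4 bonds, and everything rests on that disconnection. That ring is the only link between the chiral, esterified hexyl chain on ring C4 and the base-sensitive oxazol-5-ylmethyl arm on ring C2, so a single silver-assisted condensation of a primary amide with a bromomethyl ketone joins both halves, builds the ring and brings in the bis-heteroaryl CH2 only at the end. The ketone partner is a heterocycle-free chain already carrying the C1 14-methylpentadecanoate and three benzyl ethers: C3–C5 come from L-fucal, C1 from a Noyori ynone reduction, and the BrCH2–C(=O) unit from ester-assisted gold hydration of a bromoalkyne, which avoids enol bromination beside C1.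

Key step: step 12

Assumption: lactol 2 (anomers) and alkynol 7 (C3 epimers) are carried as mixtures, because those centres are opened or oxidised in the next operation; the acyl residue is 14-methylpentadecanoyl exactly as drawn.

**Step 1**
Reactants: 1 3,4-di-O-acetyl-L-fucal
Product: 2 3,4-di-O-acetyl-2-deoxy-L-fucopyranose (2,6-dideoxy-L-lyxo-hexopyranose 3,4-diacetate; anomeric mixture)
Conditions: PPh3·HBr (5 mol %), H2O, THF, rt
Reagents that add atoms: water, O
Why: Acid-catalysed Markovnikov hydration of the glycal enol ether protonates C2 and traps the C1 oxocarbenium ion with water, the mild phosphonium hydrobromide avoiding Ferrier loss of the C3 acetate; the anomeric centre forms as a mixture and is erased in step 2.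

**Step 2**
Reactants: 2 3,4-di-O-acetyl-2-deoxy-L-fucopyranose
Product: 4 (2S,3R,4S)-5-(1,3-dithian-2-yl)pentane-2,3,4-triol (2-deoxy-L-fucose propane-1,3-diyl dithioacetal), via diacetyl dithioacetal 3 (not isolated)
Conditions: HS(CH2)3SH, BF3·OEt2, CH2Cl2, −20 → 0 °C; Et3N, concentrate; then K2CO3 (cat.), MeOH, rt
Reagents that add atoms: propane-1,3-dithiol, SCCCS
Why: Lewis-acid thioacetalisation of a 2-deoxy lactol opens the pyranose because the second thiol closes the six-membered dithiane intramolecularly, and Zemplén-type methanolysis then removes both acetates, so C3, C4 and C5 keep their L-fucose configurations.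

**Step 3**
Reactants: 4 (2S,3R,4S)-5-(1,3-dithian-2-yl)pentane-2,3,4-triol
Product: 5 2-[(2S,3R,4S)-2,3,4-tris(benzyloxy)pentyl]-1,3-dithiane
Conditions: NaH, BnBr, n-Bu4NI (cat.), DMF, 0 °C → rt
Reagents that add atoms: benzyl bromide, BrCc1ccccc1
Why: Williamson etherification of the three secondary alkoxides; the dithiane C–H is far too weakly acidic for NaH and thioacetal sulfur is a poor nucleophile towards benzyl bromide.

**Step 4**
Reactants: 5 2-[(2S,3R,4S)-2,3,4-tris(benzyloxy)pentyl]-1,3-dithiane
Product: 6 (3S,4R,5S)-3,4,5-tris(benzyloxy)hexanal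
Conditions: I2, NaHCO3, acetone/H2O, 0 °C
Reagents that add atoms: water, O
Why: Oxidative dethioacetalisation, in which iodine activates sulfur and water hydrolyses the sulfonium ion while bicarbonate keeps the medium near neutral, so that the β-benzyloxy aldehyde (used crude) should neither eliminate nor epimerise.

**Step 5**
Reactants: 6 (3S,4R,5S)-3,4,5-tris(benzyloxy)hexanal
Product: 7 (5S,6R,7S)-5,6,7-tris(benzyloxy)-1-(trimethylsilyl)oct-1-yn-3-ol (both C3 epimers)
Conditions: Me3SiC≡CH, n-BuLi, THF, −78 °C; then 6, −78 °C; aq. NH4Cl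
Reagents that add atoms: ethynyltrimethylsilane (as its lithium acetylide), C#C[Si](C)(C)C
Why: 1,2-Addition of a lithium acetylide to an aldehyde at low temperature; the new carbinol centre forms without useful control, which does not matter because it is oxidised in step 6.

**Step 6**
Reactants: 7 (5S,6R,7S)-5,6,7-tris(benzyloxy)-1-(trimethylsilyl)oct-1-yn-3-ol
Product: 8 (5S,6R,7S)-5,6,7-tris(benzyloxy)-1-(trimethylsilyl)oct-1-yn-3-one
Conditions: Dess–Martin periodinane, CH2Cl2, 0 °C → rt
Reagents that add atoms: none
Why: Dess–Martin oxidation of a secondary propargylic alcohol under base-free conditions, which avoids β-elimination of the C5 benzyloxy group from the ynone.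

**Step 7**
Reactants: 8 (5S,6R,7S)-5,6,7-tris(benzyloxy)-1-(trimethylsilyl)oct-1-yn-3-one
Product: 10 (3R,5S,6R,7S)-5,6,7-tris(benzyloxy)oct-1-yn-3-ol, via silylated (R)-alkynol 9 (not isolated)
Conditions: Ru[(R,R)-TsDPEN](p-cymene) (16-electron amido complex, 2 mol %), i-PrOH, rt; concentrate; then K2CO3, MeOH, 0 °C → rt
Reagents that add atoms: none
Why: Noyori asymmetric transfer hydrogenation of an alkynyl ketone, in which the (R,R)-diamine–ruthenium hydride delivers hydrogen to the Si face of the carbonyl under catalyst control (the alkyne is the π-group the catalyst recognises, overriding the C5 stereocentre) to set C3 as R, 1,3-syn to C5, after which methanolic carbonate cleaves the C(sp)–Si bond.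

**Step 8**
Reactants: 10 (3R,5S,6R,7S)-5,6,7-tris(benzyloxy)oct-1-yn-3-ol; 11 14-methylpentadecanoic acid
Product: 12 (3R,5S,6R,7S)-5,6,7-tris(benzyloxy)oct-1-yn-3-yl 14-methylpentadecanoate
Conditions: DIC, DMAP (cat.), CH2Cl2, 0 °C → rt
Reagents that add atoms: none
Why: Steglich esterification acylates the only free hydroxyl through the acylpyridinium ion, forming the O–acyl bond and leaving the C3–O bond, and hence the R configuration, untouched.

**Step 9**
Reactants: 12 (3R,5S,6R,7S)-5,6,7-tris(benzyloxy)oct-1-yn-3-yl 14-methylpentadecanoate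
Product: 13 (3R,5S,6R,7S)-5,6,7-tris(benzyloxy)-1-bromooct-1-yn-3-yl 14-methylpentadecanoate
Conditions: NBS, AgNO3 (10 mol %), acetone, rt, dark
Reagents that add atoms: N-bromosuccinimide, O=C1CCC(=O)N1Br
Why: Silver-catalysed electrophilic bromination of a terminal alkyne through its silver acetylide, under neutral conditions that esters and benzyl ethers tolerate.

**Step 10**
Reactants: 13 (3R,5S,6R,7S)-5,6,7-tris(benzyloxy)-1-bromooct-1-yn-3-yl 14-methylpentadecanoate
Product: 14 (3R,5S,6R,7S)-5,6,7-tris(benzyloxy)-1-bromo-2-oxooctan-3-yl 14-methylpentadecanoate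
Conditions: Ph3PAuCl (5 mol %), AgSbF6 (5 mol %), 1,4-dioxane/H2O, rt
Reagents that add atoms: water, O
Why: Gold(I)-catalysed hydration of a halo-propargyl carboxylate with anchimeric assistance, in which the ester carbonyl adds 5-exo-dig to the activated alkyne at the carbon next to C3, water opens the dioxolenium ion and protodeauration leaves the ketone at C2 and CH2Br at C1 without ever breaking the C3–O bond.

**Step 11**
Reactants: 15 2-(1,3-oxazol-5-yl)acetic acid
Product: 17 2-(1,3-oxazol-5-yl)acetamide, via acyl imidazolide 16 (not isolated)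
Conditions: CDI, THF, rt; then NH3 (7 M in MeOH), 0 °C → rt
Reagents that add atoms: ammonia, N
Why: Carboxyl activation as the acyl imidazolide followed by aminolysis with ammonia, a standard primary amide synthesis that needs no base strong enough to touch the oxazolylmethyl CH2.

**Step 12**
Reactants: 14 (3R,5S,6R,7S)-5,6,7-tris(benzyloxy)-1-bromo-2-oxooctan-3-yl 14-methylpentadecanoate; 17 2-(1,3-oxazol-5-yl)acetamide
Product: 20 (1R,3S,4R,5S)-3,4,5-tris(benzyloxy)-1-[2-(1,3-oxazol-5-ylmethyl)-1,3-oxazol-4-yl]hexyl 14-methylpentadecanoate, via O-alkyl imidate 18 (not isolated), via 4-hydroxyoxazoline 19 (not isolated)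
Conditions: AgOTf (1.5 equiv), 17 (2.5 equiv), EtOAc, 60 °C, dark
Reagents that add atoms: none
Why: Silver(I) pulls bromide from the CH2Br carbon of 14 while the carbonyl oxygen of amide 17 attacks it in an SN2-like O-alkylation, giving imidate 18 (as its triflate salt) and with it the future O1–C5 bond. The imidate nitrogen then adds to the ketone carbonyl in a 5-exo-trig closure (N3–C4 bond) to give hydroxyoxazoline 19, and acid-promoted loss of water aromatises the ring; the closest known reaction type is the silver-assisted Blümlein–Lewy condensation of an α-bromoketone with a primary amide. No stereocentre is created, because the carbinol carbon of 19 becomes sp2 on dehydration. Regiochemistry is fixed by the substrate, since only the CH2Br carbon carries a leaving group and only the ketone can form a five-membered ring with the imidate nitrogen, so the ketone carbon must become C4 (bearing C1 of the chain) and the CH2 becomes C5. The step needs O-alkylation of the amide in preference to alkylation of a weakly basic oxazole nitrogen or participation of the C1 ester carbonyl, which the excess of amide and the halophilic silver should secure. It also needs retention at C1, which is guarded by the absence of base, by the excess amide and the oxazole nitrogens taking up the released triflic acid, and by keeping the temperature at 60 °C, conditions under which the benzyl ethers and the ester are inert.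

**Step 13**
Reactants: 20 (1R,3S,4R,5S)-3,4,5-tris(benzyloxy)-1-[2-(1,3-oxazol-5-ylmethyl)-1,3-oxazol-4-yl]hexyl 14-methylpentadecanoate
Product: 21 (1R,3S,4R,5S)-3,4,5-trihydroxy-1-[2-(1,3-oxazol-5-ylmethyl)-1,3-oxazol-4-yl]hexyl 14-methylpentadecanoate (target)
Conditions: BCl3 (1 M in CH2Cl2, excess), C6HMe5, CH2Cl2, −78 °C; then MeOH/CHCl3, −78 °C → rt
Reagents that add atoms: none
Why: Lewis-acid debenzylation at −78 °C with pentamethylbenzene trapping the benzyl cations by Friedel–Crafts alkylation should cleave the three benzyl ethers while the ester, both oxazoles (whose nitrogen-bound BCl3 disfavours ionisation at C1) and all four stereocentres stay untouched.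

**Compound list**

1 | 3,4-di-O-acetyl-L-fucal | C[C@@H]1OC=C[C@H](OC(C)=O)[C@@H]1OC(C)=O | starting material
2 | 3,4-di-O-acetyl-2-deoxy-L-fucopyranose (anomeric mixture) | C[C@@H]1OC(O)C[C@H](OC(C)=O)[C@@H]1OC(C)=O | intermediate
3 | (2S,3R,4S)-1-(1,3-dithian-2-yl)-4-hydroxypentane-2,3-diyl diacetate (3,4-di-O-acetyl-2-deoxy-L-fucose propane-1,3-diyl dithioacetal) | S1CCCSC1C[C@H](OC(C)=O)[C@H](OC(C)=O)[C@H](C)O | intermediate (not isolated)
4 | (2S,3R,4S)-5-(1,3-dithian-2-yl)pentane-2,3,4-triol | S1CCCSC1C[C@H](O)[C@H](O)[C@H](C)O | intermediate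
5 | 2-[(2S,3R,4S)-2,3,4-tris(benzyloxy)pentyl]-1,3-dithiane | S1CCCSC1C[C@H](OCc1ccccc1)[C@H](OCc1ccccc1)[C@H](C)OCc1ccccc1 | intermediate
6 | (3S,4R,5S)-3,4,5-tris(benzyloxy)hexanal | O=CC[C@H](OCc1ccccc1)[C@H](OCc1ccccc1)[C@H](C)OCc1ccccc1 | intermediate
7 | (5S,6R,7S)-5,6,7-tris(benzyloxy)-1-(trimethylsilyl)oct-1-yn-3-ol (C3 epimers) | OC(C[C@H](OCc1ccccc1)[C@H](OCc1ccccc1)[C@H](C)OCc1ccccc1)C#C[Si](C)(C)C | intermediate
8 | (5S,6R,7S)-5,6,7-tris(benzyloxy)-1-(trimethylsilyl)oct-1-yn-3-one | O=C(C[C@H](OCc1ccccc1)[C@H](OCc1ccccc1)[C@H](C)OCc1ccccc1)C#C[Si](C)(C)C | intermediate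
9 | (3R,5S,6R,7S)-5,6,7-tris(benzyloxy)-1-(trimethylsilyl)oct-1-yn-3-ol | O[C@H](C[C@H](OCc1ccccc1)[C@H](OCc1ccccc1)[C@H](C)OCc1ccccc1)C#C[Si](C)(C)C | intermediate (not isolated)
10 | (3R,5S,6R,7S)-5,6,7-tris(benzyloxy)oct-1-yn-3-ol | O[C@H](C[C@H](OCc1ccccc1)[C@H](OCc1ccccc1)[C@H](C)OCc1ccccc1)C#C | intermediate
11 | 14-methylpentadecanoic acid | CC(C)CCCCCCCCCCCCC(=O)O | starting material
12 | (3R,5S,6R,7S)-5,6,7-tris(benzyloxy)oct-1-yn-3-yl 14-methylpentadecanoate | CC(C)CCCCCCCCCCCCC(=O)O[C@H](C[C@H](OCc1ccccc1)[C@H](OCc1ccccc1)[C@H](C)OCc1ccccc1)C#C | intermediate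
13 | (3R,5S,6R,7S)-5,6,7-tris(benzyloxy)-1-bromooct-1-yn-3-yl 14-methylpentadecanoate | CC(C)CCCCCCCCCCCCC(=O)O[C@H](C[C@H](OCc1ccccc1)[C@H](OCc1ccccc1)[C@H](C)OCc1ccccc1)C#CBr | intermediate
14 | (3R,5S,6R,7S)-5,6,7-tris(benzyloxy)-1-bromo-2-oxooctan-3-yl 14-methylpentadecanoate | CC(C)CCCCCCCCCCCCC(=O)O[C@H](C[C@H](OCc1ccccc1)[C@H](OCc1ccccc1)[C@H](C)OCc1ccccc1)C(=O)CBr | intermediate
15 | 2-(1,3-oxazol-5-yl)acetic acid | OC(=O)Cc1cnco1 | starting material
16 | 1-(1H-imidazol-1-yl)-2-(1,3-oxazol-5-yl)ethan-1-one | O=C(Cc1cnco1)n1ccnc1 | intermediate (not isolated)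
17 | 2-(1,3-oxazol-5-yl)acetamide | NC(=O)Cc1cnco1 | intermediate
18 | (3R,5S,6R,7S)-5,6,7-tris(benzyloxy)-1-{[1-imino-2-(1,3-oxazol-5-yl)ethyl]oxy}-2-oxooctan-3-yl 14-methylpentadecanoate | CC(C)CCCCCCCCCCCCC(=O)O[C@H](C[C@H](OCc1ccccc1)[C@H](OCc1ccccc1)[C@H](C)OCc1ccccc1)C(=O)COC(=N)Cc1cnco1 | intermediate (not isolated)
19 | (1R,3S,4R,5S)-3,4,5-tris(benzyloxy)-1-[4-hydroxy-2-(1,3-oxazol-5-ylmethyl)-4,5-dihydro-1,3-oxazol-4-yl]hexyl 14-methylpentadecanoate (ring C4 epimers) | CC(C)CCCCCCCCCCCCC(=O)O[C@H](C[C@H](OCc1ccccc1)[C@H](OCc1ccccc1)[C@H](C)OCc1ccccc1)C1(O)COC(Cc2cnco2)=N1 | intermediate (not isolated)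
20 | (1R,3S,4R,5S)-3,4,5-tris(benzyloxy)-1-[2-(1,3-oxazol-5-ylmethyl)-1,3-oxazol-4-yl]hexyl 14-methylpentadecanoate | CC(C)CCCCCCCCCCCCC(=O)O[C@H](C[C@H](OCc1ccccc1)[C@H](OCc1ccccc1)[C@H](C)OCc1ccccc1)c1coc(Cc2cnco2)n1 | intermediate
21 | (1R,3S,4R,5S)-3,4,5-trihydroxy-1-[2-(1,3-oxazol-5-ylmethyl)-1,3-oxazol-4-yl]hexyl 14-methylpentadecanoate | CC(C)CCCCCCCCCCCCC(=O)O[C@H](C[C@H](O)[C@H](O)[C@H](C)O)c1coc(Cc2cnco2)n1 | target

**Step count**

Total: 13 steps. Longest linear sequence: 12 steps (steps 1–10, 12 and 13); step 11 is the one-step side branch.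

**Steps most likely to fail**

1. Step 12. What may go wrong: acid- and heat-driven enolisation towards C1 with erosion of its configuration, silver-assisted participation of the C1 ester carbonyl at the CH2Br carbon (acyl transfer across the ketone), or alkylation of an oxazole nitrogen in place of the amide oxygen. Fallback: setting out from terminal alkyne 12 and amide 17 and coming back to the route at 20, a gold-catalysed oxidative [3+2] annulation (Mor-DalPhosAuOMs cat., 8-methylquinoline N-oxide, PhCl, 60 °C) would turn the alkyne into an α-oxo gold carbene. The amide oxygen adds to the carbene carbon (O1–C5) and the nitrogen condenses with the new ketone (N3–C4), so the same two ring bonds form without bromide, silver or strong acid. No compound outside the list is made (F0).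

2. Step 10. What may go wrong: migration or ionisation of the propargylic acyloxy group at gold outrunning capture by water, or protodebromination of the alkyne. Fallback: setting out from 12, the bromine-free terminal alkyne is hydrated under the same ester-assisted gold catalysis (Ph3PAuCl/AgSbF6, dioxane/H2O, rt) to the methyl ketone (3R,5S,6R,7S)-5,6,7-tris(benzyloxy)-2-oxooctan-3-yl 14-methylpentadecanoate F1. Bromine in methanol at 0 °C, conditions known to brominate the less substituted α-carbon of methyl ketones (here also the one not deactivated by the acyloxy group), then brings the sequence back to the route at 14.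

3. Step 13. What may go wrong: Lewis-acid ionisation of the C1–O ester bond next to the oxazole, acyl migration from O1 to the freed O3 during the quench, or stalled cleavage because both oxazole nitrogens bind BCl3. Fallback: setting out from 20 and arriving directly at 21, neutral catalytic hydrogenolysis (H2, Pd(OH)2/C, EtOAc/MeOH, rt) removes the benzyl groups reductively without any Lewis acid. No compound outside the list is made (F0).

**Further compounds**

F1 | step 10 | (3R,5S,6R,7S)-5,6,7-tris(benzyloxy)-2-oxooctan-3-yl 14-methylpentadecanoate | CC(C)CCCCCCCCCCCCC(=O)O[C@H](C[C@H](OCc1ccccc1)[C@H](OCc1ccccc1)[C@H](C)OCc1ccccc1)C(C)=O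
F0 | step 12 | none | none
F0 | step 13 | none | none
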